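**Amounts.** The flask holds C = 0.0220 mM of catalyst against 0.044 M of substrate, the substrate charge of the violet and green runs.

in all of them: gas 8.1 mM (held)

| charge | substrate | free catalyst | remark | time |
|---|---|---|---|---|
| violet | 0.044 M | 0.025 mol% | run made earlier |  |
| green | 0.044 M | 0.038 mol% | run made earlier |  |
| teal | 0.088 M | 0.05 mol% | run made earlier |  |
| flask | 0.044 M | 0.05 mol% |  | 6.0 h |

| run | time / h | target / % | substrate / % |
|---|---|---|---|
| violet | 1.33 | 26.5 | 74.7 |
| violet | 2.50 | 43.8 | 54.2 |
| violet | 4.00 | 63.0 | 35.7 |
| violet | 5.00 | 69.7 | 28.9 |
| green | 0.417 | 13.3 | 86.5 |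
| green | 0.833 | 25.0 | 75.0 |
| green | 2.00 | 50.8 | 48.5 |
| green | 5.00 | 83.6 | 13.9 |
| teal | 0.417 | 24.3 | 76.0 |
| teal | 0.833 | 42.1 | 55.1 |
| teal | 2.00 | 77.6 | 18.7 |
| teal | 5.00 | 92.1 | 0 |

(readings scatter by 1 percentage point)

- at the start none of coupling partner is dissolved
- what may be going on: coupling partner + free catalyst -> catalyst intermediate A; catalyst intermediate A -> catalyst intermediate B; substrate + catalyst intermediate B <-> catalyst intermediate C; catalyst intermediate C -> free catalyst + target; target + free catalyst <-> isomer of the product + free catalyst; gas <-> coupling partner

1. amount of target in percent of the substrate charged, at 80 min, 3.0 h and 6.0 h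

**Specific rate.** I carry one quantity: the specific rate κ, the first-order constant of substrate loss divided by charged catalyst concentration. The green run's start gives 20.7 /mM/h. The violet run's start gives 19.9 /mM/h, so at this substrate charge the two starts read roughly in proportion to catalyst. Between 2.00 h and 5.00 h in the green run, as substrate falls from 48.5% to 13.9%, κ reads 24.9 /mM/h.

**The slowing.** I reckon the flask's pseudo-first-order constant at first as 0.454 /h. Scaling time by catalyst, I put the flask at the green run's 2.00 h state at 1.52 h, and I take its constant from then on as 0.548 /h. That rise recovers a factor of 1.20. I reckon substrate at 54.6% at 80 min, 21.5% at 3.0 h and 4.16% at 6.0 h. Its fall by a factor of 24.0 is larger than that rise, so at 6.0 h I reckon the rate down by a factor of 19.9.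

**My target.** The green run's target and substrate fall short of the charge by 0.700% at 2.00 h and 2.50% at 5.00 h. Subtracting the first at 80 min and the second later, I reckon 44.7%, 76.0% and 93.3%.

**Result.** The forecast gives 46.5%, 78% and 93.5%, reading the trend in κ thus: “This looks like saturation”. The flask gives 46.0%, 76.2% and 93.2%.

    coupling partner + free catalyst → catalyst intermediate A (k = 290 /M/s)
    catalyst intermediate A → catalyst intermediate B (k = 150 /s)
    substrate + catalyst intermediate B ⇌ catalyst intermediate C (K = 8.50 /M, k = 12.0 /M/s)
    catalyst intermediate C → free catalyst + target (k = 2.30 /s)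
    target + free catalyst ⇌ isomer of the product + free catalyst, rate k5*[free catalyst]*[target] forward; the back reaction follows from the equilibrium constant (K = 1.90, k = 3.10 /M/s)
    gas ⇌ coupling partner, rate k6*(csat - [coupling partner]) (kL = 0.00390 /s)

**What ran.** In the flask, catalyst intermediate B is the resting state, at 81.0% of the catalyst charged at 0.600 h and 98.9% at 6.00 h, while coupling partner stands at 0.00692 M and then 0.00802 M against a saturation of 8.1 mM. Target passes into isomer of the product by a net 2.82% of the substrate charged up to 6.0 h. The flask's substrate at 0.600 h gives κ = 20.3 /mM/h, beside the 20.7 /mM/h read from the green run's start. The teal run, with twice the flask's catalyst concentration and twice its substrate charge, reads 21.0 /mM/h from 0.833 h to 2.00 h.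

(The data were generated by integration from invented constants; noise was put on by code.)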